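**Retrosynthetic overview**

1. 23 ⇐ 22 (cleavage of three aryl methyl ethers) ⇐ 20 (acid: loss of both MOM groups and closure of the O1–C2 bond through the C2 benzylic cation, trans) ⇐ 19 (oxidation of the C2–B bond).
2. 19 ⇐ 13 + 17 + 15 by one three-component conjunctive coupling across the alkene that becomes C2–C3: ring A moves from boron to C2, ring B comes from the aryl triflate onto C3, and ring C already sits on C3.
3. 13 ⇐ 8 (boryl-olefination, then exchange of the diol on boron) ⇐ 6 (lithiation between the two oxygens, formylation) ⇐ 2 + 3 (Wittig, hydrogenation).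
4. Feature used: C2 and C3 of the dihydrofuran ring are neighbouring sp3 carbons carrying one aryl ring each (ring A and O1 on C2, ring B and C3a of ring C on C3), and ring C has oxygen on both carbons ortho to C3a (C4 and C7a), so either phenol can become O1.
5. Ring order: the four benzene rings are bought; the dihydrofuran ring is the only ring made and closes in step 12.

Key step: step 10

Assumption 1: the alkenyl pinacol boronate 9 is carried on as its ester 13 with the bulkier cis-1,2-dimethylacenaphthene-1,2-diol 12. β-Substituted alkenyl pinacol borates tend to hand a group directly to palladium (Suzuki–Miyaura coupling) instead of undergoing the 1,2-shift.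

Assumption 2: MandyPhos here is 1,1′-bis[bis(4-methoxy-3,5-dimethylphenyl)phosphino]-2,2′-bis[α-(dimethylamino)benzyl]ferrocene. Which antipode gives the (1R,2S) boronate cannot be predicted with certainty for this alkene. The (Sp,Sp) ligand is written; its mirror image would be taken if a first run shows the opposite sense.

**Route**

Step 1
Reactants: 1 3,5-dihydroxybenzaldehyde
Product: 2 3,5-bis(methoxymethoxy)benzaldehyde
Conditions: MOMCl, i-Pr2NEt, CH2Cl2, 0 °C to 25 °C
Reagents that add atoms: chloromethyl methyl ether, COCCl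
Why: Double O-alkylation of the phenols by the chloromethyl ether under amine base (MOM protection) leaves the aldehyde untouched and installs the ortho-directing groups needed in step 4.

Step 2
Reactants: 2 3,5-bis(methoxymethoxy)benzaldehyde; 3 (4-methoxybenzyl)triphenylphosphonium chloride
Product: 5 1-[2-(4-methoxyphenyl)ethenyl]-3,5-bis(methoxymethoxy)benzene (E/Z mixture), via phosphonium ylide 4 (not isolated)
Conditions: KOtBu, THF, 0 °C to 25 °C
Reagents that add atoms: none
Why: Wittig olefination of the aryl aldehyde with the semi-stabilised benzylic ylide should give the stilbene as an E/Z mixture, which does not matter because the double bond is reduced next.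

Step 3
Reactants: 5 1-[2-(4-methoxyphenyl)ethenyl]-3,5-bis(methoxymethoxy)benzene
Product: 6 1-[2-(4-methoxyphenyl)ethyl]-3,5-bis(methoxymethoxy)benzene
Conditions: H2 (1 atm), 10 % Pd/C, EtOAc, 25 °C
Reagents that add atoms: none
Why: Catalytic hydrogenation over Pd/C saturates the stilbene double bond, while the aryl MOM and methyl ethers, which have no benzylic C–O bond, should not be hydrogenolysed.

Step 4
Reactants: 6 1-[2-(4-methoxyphenyl)ethyl]-3,5-bis(methoxymethoxy)benzene
Product: 8 2,6-bis(methoxymethoxy)-4-[2-(4-methoxyphenyl)ethyl]benzaldehyde, via aryllithium 7 (not isolated)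
Conditions: n-BuLi, TMEDA, THF, 0 °C; DMF, 0 °C to 25 °C; aq. NH4Cl
Reagents that add atoms: N,N-dimethylformamide, CN(C)C=O
Why: Directed ortho-metalation occurs at the ring carbon flanked by both MOM ethers, the most acidic and doubly chelated position, and the aryllithium is formylated by DMF.

Step 5
Reactants: 8 2,6-bis(methoxymethoxy)-4-[2-(4-methoxyphenyl)ethyl]benzaldehyde
Product: 9 2-[(E)-2-{2,6-bis(methoxymethoxy)-4-[2-(4-methoxyphenyl)ethyl]phenyl}ethenyl]-4,4,5,5-tetramethyl-1,3,2-dioxaborolane
Conditions: Cl2CHBpin, CrCl2, LiI, THF, 25 °C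
Reagents that add atoms: 2-(dichloromethyl)-4,4,5,5-tetramethyl-1,3,2-dioxaborolane, ClC(Cl)B1OC(C)(C)C(C)(C)O1
Why: Takai–Utimoto boryl-olefination, in which the geminal dichromium reagent formed from Cl2CHBpin and CrCl2 adds to the aldehyde and eliminates to the (E)-alkenyl boronate, the E geometry following from elimination through the less crowded arrangement.

Step 6
Reactants: 9 2-[(E)-2-{2,6-bis(methoxymethoxy)-4-[2-(4-methoxyphenyl)ethyl]phenyl}ethenyl]-4,4,5,5-tetramethyl-1,3,2-dioxaborolane
Product: 10 [(E)-2-{2,6-bis(methoxymethoxy)-4-[2-(4-methoxyphenyl)ethyl]phenyl}ethenyl]boronic acid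
Conditions: NaIO4, NH4OAc, acetone/H2O, 25 °C
Reagents that add atoms: water, O
Why: Periodate cleaves the pinacol released in the hydrolysis equilibrium (glycol cleavage), which drives the pinacol ester to the free boronic acid at near-neutral pH where the MOM ethers and the alkene geometry are safe.

Step 7
Reactants: 11 acenaphthylene-1,2-dione
Product: 12 cis-1,2-dimethyl-1,2-dihydroacenaphthylene-1,2-diol (meso)
Conditions: AlMe3, toluene, 0 °C to 25 °C; aqueous work-up; recrystallisation
Reagents that add atoms: trimethylaluminium, C[Al](C)C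
Why: Twofold 1,2-addition of methyl from aluminium to the 1,2-diketone gives the tertiary diol; only the relative sense of the two new stereocentres matters, and the cis (meso) diol, the isomer that can span one boron atom, is secured by crystallisation.

Step 8
Reactants: 10 [(E)-2-{2,6-bis(methoxymethoxy)-4-[2-(4-methoxyphenyl)ethyl]phenyl}ethenyl]boronic acid; 12 cis-1,2-dimethyl-1,2-dihydroacenaphthylene-1,2-diol
Product: 13 8-[(E)-2-{2,6-bis(methoxymethoxy)-4-[2-(4-methoxyphenyl)ethyl]phenyl}ethenyl]-6b,9a-dimethyl-6b,9a-dihydroacenaphtho[1,2-d][1,3,2]dioxaborole (cis-fused; ester of 10 with diol 12)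
Conditions: MgSO4, CH2Cl2, 25 °C
Reagents that add atoms: none
Why: Condensation of a boronic acid with a 1,2-diol (boronic ester formation) is driven by the drying agent and puts on boron the bulkier diol that a β-substituted alkenyl borate needs to favour the 1,2-shift over transfer of a group to palladium.

Step 9
Reactants: 14 3,5-dimethoxyphenol
Product: 15 3,5-dimethoxyphenyl trifluoromethanesulfonate
Conditions: Tf2O, pyridine, CH2Cl2, 0 °C
Reagents that add atoms: trifluoromethanesulfonic anhydride, O=S(=O)(OS(=O)(=O)C(F)(F)F)C(F)(F)F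
Why: O-Sulfonylation of the phenol with triflic anhydride gives the aryl triflate, the electrophile that leaves a non-coordinating counter-ion on palladium.

Step 10
Reactants: 13 alkenyl boronate of step 8; 15 3,5-dimethoxyphenyl trifluoromethanesulfonate; 16 4-bromoanisole
Product: 19 8-[(1R,2S)-2-{2,6-bis(methoxymethoxy)-4-[2-(4-methoxyphenyl)ethyl]phenyl}-2-(3,5-dimethoxyphenyl)-1-(4-methoxyphenyl)ethyl]-6b,9a-dimethyl-6b,9a-dihydroacenaphtho[1,2-d][1,3,2]dioxaborole, via 4-methoxyphenyllithium 17 (not isolated), via lithium alkenyl(aryl)borate 18 (not isolated)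
Conditions: 16, t-BuLi (2 equiv), Et2O, −78 °C; 13, THF, −78 °C to 25 °C; then Pd(OAc)2 (5 mol %), (Sp,Sp)-MandyPhos (6 mol %), 15, NaOTf, THF, 60 °C
Reagents that add atoms: none
Why: Zerovalent palladium inserts into the C–O bond of triflate 15 to give a cationic aryl(ring B)palladium complex that binds the alkene of borate 18; ring A then shifts from boron to C2 on the face opposite palladium (a metal-induced 1,2-metallate shift) while palladium bonds to C3, and reductive elimination joins ring B to C3 with retention. The closest known reaction is the enantioselective conjunctive cross-coupling of β-substituted alkenylboron ate complexes with aryl triflates under Pd(OAc)2 and MandyPhos, where the acenaphthoquinone-derived diol on boron holds back direct alkenyl or aryl transfer to palladium. No ring is closed in this step. C2 and C3 are set together: the anti addition across the (E)-alkene fixes their relative configuration, and the chiral bisphosphine on palladium chooses the alkene face and hence the (S) configuration at the carbon that becomes C3. The step needs chemoselectivity for the shift over transmetalation (bulky diol, cationic palladium, NaOTf to take up the bromide left from the lithium–bromine exchange), regioselectivity (ring A can only end on the carbon bound to boron) and face selectivity at an alkene whose C3 end carries a ring with two ortho substituents, which is the untested point of the route. Only the C3 configuration has to be right, because C2 is ionised in step 12.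

Step 11
Reactants: 19 boronate of step 10
Product: 20 (1R,2S)-2-{2,6-bis(methoxymethoxy)-4-[2-(4-methoxyphenyl)ethyl]phenyl}-2-(3,5-dimethoxyphenyl)-1-(4-methoxyphenyl)ethan-1-ol
Conditions: 30 % H2O2, 3 M NaOH, THF, 0 °C to 25 °C
Reagents that add atoms: hydrogen peroxide, OO
Why: Alkaline hydrogen peroxide oxidises the C–B bond by 1,2-migration of carbon from boron to oxygen with retention, so the (1R) carbinol should form and the neighbouring diaryl carbon (the future C3) is untouched.

Step 12
Reactants: 20 (1R,2S)-alcohol of step 11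
Product: 22 (2S,3S)-3-(3,5-dimethoxyphenyl)-2-(4-methoxyphenyl)-6-[2-(4-methoxyphenyl)ethyl]-2,3-dihydro-1-benzofuran-4-ol, via open-chain triol 21 (not isolated)
Conditions: HCl (2 M in MeOH), 0.02 M, 45 °C
Reagents that add atoms: none
Why: Acid-catalysed acetal cleavage frees both phenols of ring C, the 4-methoxybenzylic alcohol ionises, and either ortho phenol closes the five-membered ring (SN1 cycloetherification) on the face away from ring B at C3, so the new C2 centre is set trans by the fixed C3 centre and by the reversibility of the closure.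

Step 13
Reactants: 22 (2S,3S)-dihydrobenzofuran of step 12
Product: 23 5-[(2S,3S)-4-hydroxy-2-(4-hydroxyphenyl)-6-[2-(4-hydroxyphenyl)ethyl]-2,3-dihydro-1-benzofuran-3-yl]benzene-1,3-diol
Conditions: BBr3 (excess), CH2Cl2, −78 °C to 0 °C; MeOH, then H2O
Reagents that add atoms: none
Why: BBr3 cleaves the three aryl methyl ethers (Lewis acid complexation, then bromide attack on methyl); with the reagent in excess every ether oxygen including that of ring A is complexed, which should disfavour ionisation of the C2–O1 bond, and neither stereocentre is touched.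

**Compound list**

1 | 3,5-dihydroxybenzaldehyde | O=Cc1cc(O)cc(O)c1 | starting material
2 | 3,5-bis(methoxymethoxy)benzaldehyde | COCOc1cc(C=O)cc(OCOC)c1 | intermediate
3 | (4-methoxybenzyl)triphenylphosphonium chloride | COc1ccc(C[P+](c2ccccc2)(c2ccccc2)c2ccccc2)cc1.[Cl-] | starting material
4 | (4-methoxybenzylidene)triphenylphosphorane | COc1ccc(C=P(c2ccccc2)(c2ccccc2)c2ccccc2)cc1 | intermediate
5 | 1-[2-(4-methoxyphenyl)ethenyl]-3,5-bis(methoxymethoxy)benzene (E/Z mixture) | COCOc1cc(C=Cc2ccc(OC)cc2)cc(OCOC)c1 | intermediate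
6 | 1-[2-(4-methoxyphenyl)ethyl]-3,5-bis(methoxymethoxy)benzene | COCOc1cc(CCc2ccc(OC)cc2)cc(OCOC)c1 | intermediate
7 | {2,6-bis(methoxymethoxy)-4-[2-(4-methoxyphenyl)ethyl]phenyl}lithium | [Li]c1c(OCOC)cc(CCc2ccc(OC)cc2)cc1OCOC | intermediate
8 | 2,6-bis(methoxymethoxy)-4-[2-(4-methoxyphenyl)ethyl]benzaldehyde | COCOc1cc(CCc2ccc(OC)cc2)cc(OCOC)c1C=O | intermediate
9 | 2-[(E)-2-{2,6-bis(methoxymethoxy)-4-[2-(4-methoxyphenyl)ethyl]phenyl}ethenyl]-4,4,5,5-tetramethyl-1,3,2-dioxaborolane | COCOc1cc(CCc2ccc(OC)cc2)cc(OCOC)c1/C=C/B1OC(C)(C)C(C)(C)O1 | intermediate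
10 | [(E)-2-{2,6-bis(methoxymethoxy)-4-[2-(4-methoxyphenyl)ethyl]phenyl}ethenyl]boronic acid | COCOc1cc(CCc2ccc(OC)cc2)cc(OCOC)c1/C=C/B(O)O | intermediate
11 | acenaphthylene-1,2-dione | O=C1C(=O)c2cccc3cccc1c23 | starting material
12 | cis-1,2-dimethyl-1,2-dihydroacenaphthylene-1,2-diol (meso) | C[C@]1(O)c2cccc3cccc(c23)[C@@]1(C)O | intermediate
13 | 8-[(E)-2-{2,6-bis(methoxymethoxy)-4-[2-(4-methoxyphenyl)ethyl]phenyl}ethenyl]-6b,9a-dimethyl-6b,9a-dihydroacenaphtho[1,2-d][1,3,2]dioxaborole (cis-fused) | COCOc1cc(CCc2ccc(OC)cc2)cc(OCOC)c1/C=C/B1O[C@]2(C)c3cccc4cccc(c34)[C@]2(C)O1 | intermediate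
14 | 3,5-dimethoxyphenol | COc1cc(O)cc(OC)c1 | starting material
15 | 3,5-dimethoxyphenyl trifluoromethanesulfonate | COc1cc(OC)cc(OS(=O)(=O)C(F)(F)F)c1 | intermediate
16 | 4-bromoanisole | COc1ccc(Br)cc1 | starting material
17 | 4-methoxyphenyllithium | [Li]c1ccc(OC)cc1 | intermediate
18 | lithium borate from 13 and 17 (configuration at boron not defined) | [Li+].COCOc1cc(CCc2ccc(OC)cc2)cc(OCOC)c1/C=C/[B-]1(c2ccc(OC)cc2)O[C@]2(C)c3cccc4cccc(c34)[C@]2(C)O1 | intermediate
19 | 8-[(1R,2S)-2-{2,6-bis(methoxymethoxy)-4-[2-(4-methoxyphenyl)ethyl]phenyl}-2-(3,5-dimethoxyphenyl)-1-(4-methoxyphenyl)ethyl]-6b,9a-dimethyl-6b,9a-dihydroacenaphtho[1,2-d][1,3,2]dioxaborole | COc1ccc(cc1)[C@H](B1O[C@]2(C)c3cccc4cccc(c34)[C@]2(C)O1)[C@H](c1c(OCOC)cc(CCc2ccc(OC)cc2)cc1OCOC)c1cc(OC)cc(OC)c1 | intermediate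
20 | (1R,2S)-2-{2,6-bis(methoxymethoxy)-4-[2-(4-methoxyphenyl)ethyl]phenyl}-2-(3,5-dimethoxyphenyl)-1-(4-methoxyphenyl)ethan-1-ol | COc1ccc(cc1)[C@H](O)[C@H](c1c(OCOC)cc(CCc2ccc(OC)cc2)cc1OCOC)c1cc(OC)cc(OC)c1 | intermediate
21 | 2-[(1S,2R)-1-(3,5-dimethoxyphenyl)-2-hydroxy-2-(4-methoxyphenyl)ethyl]-5-[2-(4-methoxyphenyl)ethyl]benzene-1,3-diol | COc1ccc(cc1)[C@H](O)[C@H](c1c(O)cc(CCc2ccc(OC)cc2)cc1O)c1cc(OC)cc(OC)c1 | intermediate
22 | (2S,3S)-3-(3,5-dimethoxyphenyl)-2-(4-methoxyphenyl)-6-[2-(4-methoxyphenyl)ethyl]-2,3-dihydro-1-benzofuran-4-ol | COc1ccc(CCc2cc(O)c3c(c2)O[C@H](c2ccc(OC)cc2)[C@H]3c2cc(OC)cc(OC)c2)cc1 | intermediate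
23 | 5-[(2S,3S)-4-hydroxy-2-(4-hydroxyphenyl)-6-[2-(4-hydroxyphenyl)ethyl]-2,3-dihydro-1-benzofuran-3-yl]benzene-1,3-diol | Oc1ccc(CCc2cc(O)c3c(c2)O[C@H](c2ccc(O)cc2)[C@H]3c2cc(O)cc(O)c2)cc1 | target

**Step count**

Total: 13 steps. Longest linear sequence: 11 steps (steps 1 to 6, 8, 10 to 13); steps 7 and 9 are side branches.

**Steps most likely to fail**

Step 10. The borate may pass its alkenyl or aryl group straight to palladium, palladium may fail to bind an alkene whose C3 end carries the 2,6-disubstituted ring C, or it may bind with poor face selectivity. The fallback moves ring C from the alkene to the electrophile, so that the alkene carries only ring B.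
- It sets out from aryllithium 7, which is made from 6 as in step 4. Quenching with 1,2-dibromotetrachloroethane should give 2-bromo-5-[2-(4-methoxyphenyl)ethyl]-1,3-bis(methoxymethoxy)benzene F1.
- Commercial 1-ethynyl-3,5-dimethoxybenzene is hydroborated with catecholborane to the (E)-alkenyl catechol boronate F2 (not isolated). Exchange with diol 12 should give the styryl boronate F3.
- F3 and lithium reagent 17 give the borate F4 (not isolated). This is coupled with F1 under Pd(OAc)2, (Rp,Rp)-MandyPhos (antipode of that chosen in step 10) and NaOTf to give the boronate F5.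
- F5 is the epimer of 19 at the boron-bearing carbon, with the same configuration at the future C3. Ring C and ring A now add anti across an alkene in which ring B and boron are trans.
- Oxidation as in step 11 should give the alcohol F6. The acid treatment of step 12 frees the triol F7 (not isolated) and ionises the benzylic carbon, so the sequence comes back to the route at 22.

Step 13. The Lewis acid may ionise the C2–O1 bond of the 2-(4-oxyaryl)dihydrobenzofuran, leading to ring opening, loss of the C3 proton or oligomerisation. The fallback cleaves the ethers while C2 still carries boron and forms the ring last.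
- It sets out from 19. BBr3 in CH2Cl2 should cleave the MOM and methyl ethers and strip the diol from boron, and aqueous work-up should give the hexaphenol boronic acid F9.
- Oxidation with NaBO3·4H2O in THF/H2O should give the benzylic alcohol F10.
- The 4-hydroxybenzylic carbon of F10 ionises to a para-quinone methide in dilute acid (acetic acid in methanol, 25 °C) and is trapped by an ortho phenol. The sequence comes back to the route at 23, expected as the trans isomer.

Step 12. The benzylic cation may lose the C3 proton to give a triarylethene, destroying the only stereocentre that has to be kept, or it may alkylate an arene before the phenol closes. The fallback closes the ring by SN2 displacement.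
- It sets out from 19. Methanolic HCl at 25 °C should remove the MOM groups with the C–B bond in place, giving the diphenol boronate F8.
- NaBO3·4H2O should oxidise F8 to triol 21, here isolated.
- Mitsunobu cyclodehydration (PPh3, diisopropyl azodicarboxylate, THF, 0 °C) displaces the activated benzylic alcohol by an ortho phenol with inversion and comes back to the route at 22.
- The (1R,2S) relationship set by the anti addition of step 10 is the one that gives the trans ring on inversion.

**Further compounds**

F1 | step 10 | 2-bromo-5-[2-(4-methoxyphenyl)ethyl]-1,3-bis(methoxymethoxy)benzene | COCOc1cc(CCc2ccc(OC)cc2)cc(OCOC)c1Br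
F2 | step 10 | 2-[(E)-2-(3,5-dimethoxyphenyl)ethenyl]-1,3,2-benzodioxaborole | COc1cc(/C=C/B2Oc3ccccc3O2)cc(OC)c1
F3 | step 10 | 8-[(E)-2-(3,5-dimethoxyphenyl)ethenyl]-6b,9a-dimethyl-6b,9a-dihydroacenaphtho[1,2-d][1,3,2]dioxaborole (cis-fused) | COc1cc(/C=C/B2O[C@]3(C)c4cccc5cccc(c45)[C@]3(C)O2)cc(OC)c1
F4 | step 10 | lithium borate from F3 and 17 (configuration at boron not defined) | [Li+].COc1cc(/C=C/[B-]2(c3ccc(OC)cc3)O[C@]3(C)c4cccc5cccc(c45)[C@]3(C)O2)cc(OC)c1
F5 | step 10 | 8-[(1S,2S)-2-{2,6-bis(methoxymethoxy)-4-[2-(4-methoxyphenyl)ethyl]phenyl}-2-(3,5-dimethoxyphenyl)-1-(4-methoxyphenyl)ethyl]-6b,9a-dimethyl-6b,9a-dihydroacenaphtho[1,2-d][1,3,2]dioxaborole | COc1ccc(cc1)[C@@H](B1O[C@]2(C)c3cccc4cccc(c34)[C@]2(C)O1)[C@H](c1c(OCOC)cc(CCc2ccc(OC)cc2)cc1OCOC)c1cc(OC)cc(OC)c1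
F6 | step 10 | (1S,2S)-2-{2,6-bis(methoxymethoxy)-4-[2-(4-methoxyphenyl)ethyl]phenyl}-2-(3,5-dimethoxyphenyl)-1-(4-methoxyphenyl)ethan-1-ol | COc1ccc(cc1)[C@@H](O)[C@H](c1c(OCOC)cc(CCc2ccc(OC)cc2)cc1OCOC)c1cc(OC)cc(OC)c1
F7 | step 10 | 2-[(1S,2S)-1-(3,5-dimethoxyphenyl)-2-hydroxy-2-(4-methoxyphenyl)ethyl]-5-[2-(4-methoxyphenyl)ethyl]benzene-1,3-diol | COc1ccc(cc1)[C@@H](O)[C@H](c1c(O)cc(CCc2ccc(OC)cc2)cc1O)c1cc(OC)cc(OC)c1
F8 | step 12 | 2-[(1S,2R)-2-(6b,9a-dimethyl-6b,9a-dihydroacenaphtho[1,2-d][1,3,2]dioxaborol-8-yl)-1-(3,5-dimethoxyphenyl)-2-(4-methoxyphenyl)ethyl]-5-[2-(4-methoxyphenyl)ethyl]benzene-1,3-diol | COc1ccc(cc1)[C@H](B1O[C@]2(C)c3cccc4cccc(c34)[C@]2(C)O1)[C@H](c1c(O)cc(CCc2ccc(OC)cc2)cc1O)c1cc(OC)cc(OC)c1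
F9 | step 13 | [(1R,2S)-2-{2,6-dihydroxy-4-[2-(4-hydroxyphenyl)ethyl]phenyl}-2-(3,5-dihydroxyphenyl)-1-(4-hydroxyphenyl)ethyl]boronic acid | Oc1ccc(cc1)[C@H](B(O)O)[C@H](c1c(O)cc(CCc2ccc(O)cc2)cc1O)c1cc(O)cc(O)c1
F10 | step 13 | 2-[(1S,2R)-1-(3,5-dihydroxyphenyl)-2-hydroxy-2-(4-hydroxyphenyl)ethyl]-5-[2-(4-hydroxyphenyl)ethyl]benzene-1,3-diol | Oc1ccc(cc1)[C@H](O)[C@H](c1c(O)cc(CCc2ccc(O)cc2)cc1O)c1cc(O)cc(O)c1
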